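## Analysis of the target

Compound 32 is a B-type prodelphinidin trimer, (−)-epigallocatechin-(4β→8)-(−)-epigallocatechin 3-O-gallate-(4β→8)-(−)-epigallocatechin. Each of its three flavan-3-ol units has a phloroglucinol-type ring A, a dihydropyran ring C and a pyrogallol ring B; the units are joined by two C4→C8 bonds, and only the middle unit carries a galloyl ester on O3. There are eight stereocentres: C2 and C3 of every unit are (2R,3R) with aryl and oxygen cis, and C4 of the top and of the middle unit bears the next ring A trans to its own C3 oxygen, so all three units share one absolute sense. Eighteen phenols and two secondary alcohols are free; the pyrogallol rings oxidise readily, the gallate is base-labile, C2 can epimerise by ring opening once the phenols are free, and both interflavan bonds are doubly benzylic bonds between electron-rich rings that ionise under acid. The synthesis is hard because two different interflavan bonds must be made at C8 and not at C6, one of three secondary oxygens must be acylated, and C4 must be set twice without scrambling bonds already in place. The strategy rests on ring A of the bottom unit, the terminal unit whose C4 is a methylene: C8a carries the ring oxygen O1, the adjacent C8 carries C4 of the middle unit, and the C7 oxygen sits on the far side of C8. A heteroatom and a carbon substituent on neighbouring ring carbons can be installed in one operation across an aryne; the C7 oxygen fixes the polarisation of that aryne, and the C2 oxygen can reach C8a through the three atoms C2, C3 and C4 that hang from C4a. The bottom ring C and the lower interflavan bond can therefore be made together under basic organomagnesium conditions, in which nothing in the molecule ionises.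

## Retrosynthetic reasoning

Target 32 is traced back to its icosa-O-benzyl ether 31. Benzyl on all twenty hydroxyls gives one neutral, final deprotection that leaves the gallate and the interflavan bonds alone.

In 31 the middle ring C is cut at O1–C2 and C3–C4. This leads to the o-quinone methide 30, formed from the o-hydroxy diarylmethanol 29, and to the (Z)-enol gallate 28. The cut is made here because 28 brings C2, C3, ring B and the ester in one piece, so only the middle O3 is ever acylated. It also makes the configuration of the carbinol carbon of 29 irrelevant, since that carbon is planar in 30. The forward cycloaddition has to keep the alkene geometry (2,3-cis), place the C4 aryl group trans to O3, and choose the correct diene face.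

Phenol 29 comes from its allyl ether 25. An acetal protecting group on this oxygen would need acid for its removal, and acid would ionise the carbinol at the same moment. An allyl ether can be removed under neutral conditions, so the phenol is freed first and the quinone methide is generated afterwards in a controlled way.

Carbinol 25 is cut at two bonds of the bottom unit: O1–C8a and C8–C4(middle). Both bonds lie on adjacent carbons of ring A, so they are assigned to one aryne, 23. Its C8a accepts the tethered C2 alkoxide, and its C8 then becomes the arylmagnesium 24, which adds to aldehyde 21. The precursor is the 2-iodoaryl sulfonate 14, which is converted to 23 through 22. This disconnection closes ring C with retention at C2 and makes the lower interflavan bond without acid, so the existing upper interflavan bond of 21 is never at risk.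

Sulfonate 14 comes from iodophenol 13, and 13 from phenol 12. Iodination is placed before sulfonylation because the free hydroxyl directs the halogen to the ortho carbon (the future C8), and because the sulfonate cannot be present while organometallic reagents act on the ring.

In 12 the C4–C4a bond is cut, giving the primary sulfonate 6 and the arylmagnesium 10, which is made from aryl iodide 9 and coupled through 11. Iodide 9 comes from 8 and the commercial phenol 7. Ring A is bought rather than built, and the bond is made at a primary carbon, so no stereocentre is touched.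

Sulfonate 6 comes from diol 5 and the aldol adduct 4. Adduct 4 is cut at C2–C3 into aldehyde 2 and the glycolate imide 1, reacting through enolate 3. The retained C2–O bond turns a syn (Fischer threo) hydroxyl/benzyloxy pair into the 2,3-cis chroman, so the aldol has to be syn-selective. The glycolate aldol also delivers the C3 oxygen already benzylated and the C2 oxygen free. That differentiation is essential: a free C3 alkoxide would close a five-membered ring on C8a.

Aldehyde 21 is simplified through salicylaldehyde 20 to phenol 19, and 19 is cut at the upper interflavan bond into the C4 electrophile 18 and phenol 7. Electrophile 18 comes from 17, 16 and natural 15, which supplies C2 and C3 of the top unit. The free hydroxyl of 7 steers the arylation to its ortho carbon and then the formylation to the other ortho carbon. This is exactly the 1,2,3-pattern (CHO, O, C8 substituent) needed for the middle ring A.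

Enol ester 28 is cut at the enol C–O bond into alkyne 26 and acid 27, and 26 comes from aldehyde 2 by one-carbon homologation.

## Alternatives that were turned down

Alternative 1: The three bonds C8–C8a, C6–C7 and C4a–C8a of bottom ring A would be cut. That ring would be built by a vinylketene benzannulation between a cyclobutenone carrying the bottom C2/C3 chain and an alkynyl silyl ether placed on C4 of a finished top–middle dimer gallate. Heating should lead through four pericyclic events to the hexasubstituted phenol A1.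
- For it: the substitution pattern of the new ring follows from the connectivity of the partners, so the C8 attachment and the free C8a hydroxyl are unambiguous. All stereocentres of the top and middle units would come from natural flavan units by established cationic coupling. On this point it is stronger than the chosen route, which has to create C2, C3 and C4 of the middle unit late.
- Against it: the ring that is constructed is one that can be bought. The alkynyl ether sits on a doubly benzylic, ionisable C4 next to an ester and must survive prolonged heating. The cyclobutenone with its chiral chain needs a long synthesis of its own. A1 still has ring C open, so a closure with inversion at the benzylic C2 (a centre prone to ionisation) and two silyl removals remain.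
- Comparison: the chosen route keeps ring A from 7, closes ring C with retention in the same operation that forms the interflavan bond, and reaches its key precursor in fewer steps. In exchange it accepts a late stereo-determining cycloaddition.

Alternative 2: The top ring C would be cut at C4–C4a and O1–C2. A secondary-amine catalyst would convert a C8 acrolein on a middle–bottom dimer gallate into its iminium ion, an electron-rich phenol would add through its ortho carbon, and the phenol oxygen would close the lactol A2.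
- For it: the key step belongs to a well-precedented reaction type and sets the top C4 under catalyst control. On precedent it is stronger than the aryne relay.
- Against it: A2 has neither ring B at C2 nor an oxygen at C3. Installing both, cis to each other and in the correct absolute sense, on a substrate that already carries the gallate needs several further steps with weak stereocontrol, and aryl-metal reagents would attack the ester. The β-carbon of the acrolein is flanked by two ortho substituents and is hindered. Natural 15 supplies these three stereocentres for nothing.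
- Comparison: the chosen route uses 15 for the top unit and spends its one unprecedented step on a transformation that leaves the finished chroman and the interflavan bond behind, not a lactol that has to be rebuilt.

Alternative 3: The bottom ring C would be cut at C4–C4a. A Lewis acid in a fluorinated alcohol would activate a terminal epoxide carried on an aryl ether, and the free ortho carbon would attack the CH2 terminus to give A3, with a bromine blocking C6.
- For it: epoxide–arene cyclisations are known, C2 and C3 come from an epoxy alcohol, the 3-hydroxyl emerges free, and only hydrogenolysis follows. On precedent and on the length of the end game it is stronger than the chosen route.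
- Against it: the step is run with a strong Lewis acid on a complete trimer whose two interflavan bonds ionise under exactly such conditions. The secondary benzylic aryl ether O1–C2 has to be made stereospecifically on a di-ortho-substituted phenol beforehand, and it can itself ionise and epimerise C2. Attack at the internal epoxide carbon would give a dihydrobenzofuran. A blocking bromine has to be carried.
- Comparison: the chosen route forms the bonds of the bottom unit under basic conditions, where neither C2 nor the interflavan bonds can ionise, and it needs no blocking group because the tether and the C7 oxygen fix the regiochemistry.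

Key step: step 15

Assumption: 1, 7 and 27 are treated as catalogue compounds, and the carbinol carbon of 25 and 29 is left unassigned because both epimers give the same 30.

## Route

Step 1
Reactants: 1 (S)-4-benzyl-3-[(benzyloxy)acetyl]oxazolidin-2-one; 2 3,4,5-tris(benzyloxy)benzaldehyde
Product: 4 (S)-4-benzyl-3-[(2S,3R)-2-(benzyloxy)-3-hydroxy-3-[3,4,5-tris(benzyloxy)phenyl]propanoyl]oxazolidin-2-one, via dibutylboron (Z)-enolate 3 (not isolated)
Conditions: Bu2BOTf, Et3N, CH2Cl2, −78 → 0 °C; 2, −78 → 0 °C; H2O2, pH 7 buffer, MeOH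
Reagents that add atoms: none
Why: Evans syn aldol of a glycolate imide: the (Z)-boron enolate 3 reacts through a closed chair transition state on the face opposite the auxiliary benzyl group and should give the 2,3-syn adduct. Its C3(R) and C2(S) become C2 and C3 of the bottom unit, with the C3 oxygen already benzylated and the C2 oxygen free.

Step 2
Reactants: 4 (S)-4-benzyl-3-[(2S,3R)-2-(benzyloxy)-3-hydroxy-3-[3,4,5-tris(benzyloxy)phenyl]propanoyl]oxazolidin-2-one
Product: 5 (1R,2R)-2-(benzyloxy)-1-[3,4,5-tris(benzyloxy)phenyl]propane-1,3-diol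
Conditions: LiBH4, MeOH (1 equiv), THF, 0 °C
Reagents that add atoms: none
Why: Reductive cleavage of the N-acyl oxazolidinone by hydride attack at the exocyclic carbonyl; neither stereocentre is involved and the auxiliary is recovered.

Step 3
Reactants: 5 (1R,2R)-2-(benzyloxy)-1-[3,4,5-tris(benzyloxy)phenyl]propane-1,3-diol
Product: 6 (2R,3R)-2-(benzyloxy)-3-hydroxy-3-[3,4,5-tris(benzyloxy)phenyl]propyl 4-methylbenzenesulfonate
Conditions: TsCl, Et3N, DMAP (cat.), CH2Cl2, 0 °C
Reagents that add atoms: 4-methylbenzenesulfonyl chloride, Cc1ccc(cc1)S(Cl)(=O)=O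
Why: Selective sulfonylation of the primary hydroxyl; the secondary benzylic hydroxyl is more hindered and should stay free at 0 °C with one equivalent of reagent.

Step 4
Reactants: 7 3,5-bis(benzyloxy)phenol
Product: 8 3,5-bis(benzyloxy)-2-iodophenol
Conditions: NIS, CH2Cl2, −20 → 0 °C, dark
Reagents that add atoms: N-iodosuccinimide, O=C1CCC(=O)N1I
Why: Electrophilic aromatic iodination of a 3,5-dialkoxyphenol; the two equivalent carbons between hydroxyl and benzyloxy are less hindered than the carbon between the two benzyloxy groups, so mono-iodination ortho to the hydroxyl is expected.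

Step 5
Reactants: 8 3,5-bis(benzyloxy)-2-iodophenol
Product: 9 [3,5-bis(benzyloxy)-2-iodophenoxy]tri(propan-2-yl)silane
Conditions: TIPSOTf, 2,6-lutidine, CH2Cl2, 0 °C
Reagents that add atoms: triisopropylsilyl trifluoromethanesulfonate, CC(C)[Si](OS(=O)(=O)C(F)(F)F)(C(C)C)C(C)C
Why: Silylation of the phenol with a silyl triflate; the bulky silyl ether tolerates the arylmagnesium chemistry of the next step and is removed by fluoride.

Step 6
Reactants: 9 [3,5-bis(benzyloxy)-2-iodophenoxy]tri(propan-2-yl)silane; 6 (2R,3R)-2-(benzyloxy)-3-hydroxy-3-[3,4,5-tris(benzyloxy)phenyl]propyl 4-methylbenzenesulfonate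
Product: 12 (1R,2R)-2-(benzyloxy)-3-[2,4-bis(benzyloxy)-6-hydroxyphenyl]-1-[3,4,5-tris(benzyloxy)phenyl]propan-1-ol, via arylmagnesium iodide 10 (not isolated), via triisopropylsilyl ether 11 (not isolated)
Conditions: 9, Mg, LiCl, THF, rt; 6 + MeMgCl (1 equiv), THF, −40 °C; CuI (10 mol%), −20 °C → rt; then TBAF, 0 °C
Reagents that add atoms: none
Why: Magnesium insertion gives Grignard reagent 10, and CuI-catalysed cross-coupling of a Grignard reagent with a primary alkyl sulfonate forms C4–C4a while the secondary hydroxyl is masked as its chloromagnesium alkoxide. Fluoride then cleaves the aryl silyl ether of 11 in the same flask; the stereocentres are not involved.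

Step 7
Reactants: 12 (1R,2R)-2-(benzyloxy)-3-[2,4-bis(benzyloxy)-6-hydroxyphenyl]-1-[3,4,5-tris(benzyloxy)phenyl]propan-1-ol
Product: 13 (1R,2R)-2-(benzyloxy)-3-[4,6-bis(benzyloxy)-2-hydroxy-3-iodophenyl]-1-[3,4,5-tris(benzyloxy)phenyl]propan-1-ol
Conditions: NIS, CH2Cl2, −40 → 0 °C, dark
Reagents that add atoms: N-iodosuccinimide, O=C1CCC(=O)N1I
Why: Electrophilic iodination of the most electron-rich ring at the remaining carbon ortho to the free hydroxyl (the future C8). The para carbon is shielded by two benzyloxy groups, one of them pushed towards it by the new side chain; the halogenation of 5,7-dibenzyloxyflavans at C8 is the analogy.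

Step 8
Reactants: 13 (1R,2R)-2-(benzyloxy)-3-[4,6-bis(benzyloxy)-2-hydroxy-3-iodophenyl]-1-[3,4,5-tris(benzyloxy)phenyl]propan-1-ol
Product: 14 3,5-bis(benzyloxy)-2-[(2R,3R)-2-(benzyloxy)-3-hydroxy-3-[3,4,5-tris(benzyloxy)phenyl]propyl]-6-iodophenyl 4-chlorobenzenesulfonate
Conditions: 4-ClC6H4SO2Cl, K2CO3, acetone, rt
Reagents that add atoms: 4-chlorobenzenesulfonyl chloride, O=S(=O)(Cl)c1ccc(Cl)cc1
Why: Sulfonylation of the phenoxide; the weak base deprotonates only the phenol, so the secondary alcohol should remain free.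

Step 9
Reactants: 15 (−)-epigallocatechin
Product: 16 5,7,3',4',5'-penta-O-benzyl-(−)-epigallocatechin
Conditions: BnBr, K2CO3, DMF, 0 °C → rt, N2, dark
Reagents that add atoms: benzyl bromide, BrCc1ccccc1
Why: Williamson etherification of the five phenols with a weak base, which leaves the aliphatic 3-hydroxyl and the C2 configuration untouched.

Step 10
Reactants: 16 5,7,3',4',5'-penta-O-benzyl-(−)-epigallocatechin
Product: 17 3,5,7,3',4',5'-hexa-O-benzyl-(−)-epigallocatechin
Conditions: NaH, BnBr, Bu4NI (cat.), DMF, 0 °C → rt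
Reagents that add atoms: benzyl bromide, BrCc1ccccc1
Why: Williamson etherification of the secondary alcohol through its sodium alkoxide; with all phenols capped, C2 cannot epimerise by ring opening.

Step 11
Reactants: 17 3,5,7,3',4',5'-hexa-O-benzyl-(−)-epigallocatechin
Product: 18 4β-(2-ethoxyethoxy)-3,5,7,3',4',5'-hexa-O-benzyl-(−)-epigallocatechin
Conditions: DDQ, HOCH2CH2OEt, CH2Cl2, rt
Reagents that add atoms: 2-ethoxyethanol, CCOCCO
Why: Benzylic oxidation: DDQ abstracts hydride from C4, which is activated by the 5,7-dioxygenated ring A, and the alcohol captures the cation trans to the C3 substituent.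

Step 12
Reactants: 18 4β-(2-ethoxyethoxy)-3,5,7,3',4',5'-hexa-O-benzyl-(−)-epigallocatechin; 7 3,5-bis(benzyloxy)phenol
Product: 19 3,5-bis(benzyloxy)-2-[3,5,7,3',4',5'-hexa-O-benzyl-(−)-epigallocatechin-4β-yl]phenol
Conditions: 7 (4 equiv), BF3·OEt2, CH2Cl2, −78 → −30 °C
Reagents that add atoms: none
Why: Lewis-acid ionisation of the C4 ether followed by Friedel–Crafts capture by the phenol at its less hindered ortho carbon. Attack anti to the 3-benzyloxy group sets C4 of the top unit as 4β (3,4-trans), and the excess of 7 suppresses double alkylation.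

Step 13
Reactants: 19 3,5-bis(benzyloxy)-2-[3,5,7,3',4',5'-hexa-O-benzyl-(−)-epigallocatechin-4β-yl]phenol
Product: 20 4,6-bis(benzyloxy)-2-hydroxy-3-[3,5,7,3',4',5'-hexa-O-benzyl-(−)-epigallocatechin-4β-yl]benzaldehyde
Conditions: MgCl2, Et3N, (CH2O)n, MeCN, reflux
Reagents that add atoms: paraformaldehyde (as formaldehyde), C=O
Why: Casnati–Skattebøl ortho-formylation: formaldehyde is delivered within the magnesium phenoxide to the only free ortho carbon, and a second formaldehyde oxidises the benzylic alkoxide, so the carbon between the two benzyloxy groups is not touched.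

Step 14
Reactants: 20 4,6-bis(benzyloxy)-2-hydroxy-3-[3,5,7,3',4',5'-hexa-O-benzyl-(−)-epigallocatechin-4β-yl]benzaldehyde
Product: 21 2-(allyloxy)-4,6-bis(benzyloxy)-3-[3,5,7,3',4',5'-hexa-O-benzyl-(−)-epigallocatechin-4β-yl]benzaldehyde
Conditions: allyl bromide, K2CO3, DMF, 50 °C
Reagents that add atoms: allyl bromide, C=CCBr
Why: Williamson allylation of the chelated phenol; the allyl ether survives Grignard reagents and can later be removed without acid.

Step 15
Reactants: 14 3,5-bis(benzyloxy)-2-[(2R,3R)-2-(benzyloxy)-3-hydroxy-3-[3,4,5-tris(benzyloxy)phenyl]propyl]-6-iodophenyl 4-chlorobenzenesulfonate; 21 2-(allyloxy)-4,6-bis(benzyloxy)-3-[3,5,7,3',4',5'-hexa-O-benzyl-(−)-epigallocatechin-4β-yl]benzaldehyde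
Product: 25 [2-(allyloxy)-4,6-bis(benzyloxy)-3-(hexa-O-benzyl-epigallocatechin-4β-yl)phenyl](hexa-O-benzyl-epigallocatechin-8-yl)methanol (both carbinol epimers), via magnesiated sulfonate 22 (not isolated), via aryne 23 (not isolated), via 8-chromanylmagnesium chloride 24 (not isolated)
Conditions: iPrMgCl·LiCl (2.1 equiv), THF, −78 → 0 °C; then 21, LaCl3·2LiCl, 0 °C → rt
Reagents that add atoms: none
Why: Proposed new method: the first equivalent of iPrMgCl·LiCl deprotonates the C2 carbinol and the second exchanges the C8 iodide, which is activated by the two flanking oxygen substituents, to give 22; on warming, 22 loses 4-chlorobenzenesulfonate from C8a and becomes the C8–C8a aryne 23. The tethered chloromagnesium alkoxide adds to C8a in a 6-exo mode (the attacked aryne bond lies outside the ring being formed), which makes O1–C8a, closes ring C and leaves the carbanion on C8 as arylmagnesium 24. Flanked by O1 and the C7 benzyloxy group, 24 is inductively stabilised and long-lived; it adds to the aldehyde of 21, with LaCl3·2LiCl assisting the hindered carbonyl addition, and forms C8–C4. The closest known reaction types are aryne generation from 2-iodoaryl arenesulfonates by iodine–magnesium exchange with addition of magnesium thiolates or amides and aldehyde trapping of the resulting arylmagnesium, and the intramolecular alkoxide–aryne cyclisation to chromans; using a tethered alkoxide as the first nucleophile of such a relay is the new element. The regiochemistry of aryne capture is doubly secured: the three-atom tether can only reach C8a, and the C7 oxygen polarises the aryne so that the nucleophile enters at the distal carbon and the charge ends next to oxygen. C2 and C3 are untouched because the C2–O bond is never broken, so the syn pair of 14 becomes the 2,3-cis chroman; the only new stereocentre is the carbinol carbon, which is not controlled and need not be, since it is planar in 30. The step needs exchange at iodine to be faster than attack of the Grignard reagent at sulfur, which −78 °C should secure, and cyclisation to precede carbonyl addition, which is secured by adding 21 only after the aryne has been consumed.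

Step 16
Reactants: 2 3,4,5-tris(benzyloxy)benzaldehyde
Product: 26 1,2,3-tris(benzyloxy)-5-ethynylbenzene
Conditions: dimethyl (1-diazo-2-oxopropyl)phosphonate, K2CO3, MeOH/THF, rt
Reagents that add atoms: dimethyl (1-diazo-2-oxopropyl)phosphonate, CC(=O)C(=[N+]=[N-])P(=O)(OC)OC
Why: Ohira–Bestmann homologation: methanolysis frees the diazomethylphosphonate anion, which converts the aldehyde into the terminal alkyne through a vinylidene carbene.

Step 17
Reactants: 26 1,2,3-tris(benzyloxy)-5-ethynylbenzene; 27 3,4,5-tris(benzyloxy)benzoic acid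
Product: 28 (Z)-2-[3,4,5-tris(benzyloxy)phenyl]ethenyl 3,4,5-tris(benzyloxy)benzoate
Conditions: [RuCl2(p-cymene)]2 (cat.), P(4-ClC6H4)3, DMAP, toluene, 60 °C
Reagents that add atoms: none
Why: Anti-Markovnikov addition of a carboxylic acid to a terminal alkyne through a vinylidene complex formed from [RuCl2(p-cymene)]2; carboxylate attack on the vinylidene carbon gives the (Z)-enol ester.

Step 18
Reactants: 25 [2-(allyloxy)-4,6-bis(benzyloxy)-3-(hexa-O-benzyl-epigallocatechin-4β-yl)phenyl](hexa-O-benzyl-epigallocatechin-8-yl)methanol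
Product: 29 [4,6-bis(benzyloxy)-2-hydroxy-3-(hexa-O-benzyl-epigallocatechin-4β-yl)phenyl](hexa-O-benzyl-epigallocatechin-8-yl)methanol
Conditions: Pd(PPh3)4 (cat.), morpholine, THF, rt; filtration through Et3N-deactivated silica
Reagents that add atoms: none
Why: Deallylation by zerovalent palladium through a π-allyl complex that the amine intercepts; the neutral conditions keep the ionisable diarylmethanol intact.

Step 19
Reactants: 29 [4,6-bis(benzyloxy)-2-hydroxy-3-(hexa-O-benzyl-epigallocatechin-4β-yl)phenyl](hexa-O-benzyl-epigallocatechin-8-yl)methanol; 28 (Z)-2-[3,4,5-tris(benzyloxy)phenyl]ethenyl 3,4,5-tris(benzyloxy)benzoate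
Product: 31 icosa-O-benzyl-epigallocatechin-(4β→8)-epigallocatechin 3-O-gallate-(4β→8)-epigallocatechin, via o-quinone methide 30 (not isolated)
Conditions: TRIP [3,3'-bis(2,4,6-triisopropylphenyl)-1,1'-binaphthyl-2,2'-diyl hydrogen phosphate] (10 mol%; enantiomer chosen for the (2R,3R) middle unit of 31), 28 (3 equiv), 4 Å MS, CH2Cl2, 0 °C → rt
Reagents that add atoms: none
Why: Proposed new method: the acid dehydrates 29 to o-quinone methide 30, an electron-poor heterodiene with C4 as its electrophilic and the carbonyl oxygen as its nucleophilic end, while in the β-acyloxystyrene 28 the electron-rich aryl group makes the acyloxy-bearing carbon the nucleophilic one, so C3–C4 and O1–C2 form with the regiochemistry of a flavan-3-ol ester. Suprafacial addition to the (Z)-alkene gives 2,3-cis, approach with the dienophile substituents turned away from the C4 aryl group (exo) gives 3,4-trans, and the diene face is chosen by the hydrogen-bonded chiral phosphate together with the C8 flavanyl group. The closest known reaction type is the chiral phosphoric acid-catalysed inverse-demand oxa-Diels–Alder reaction of o-quinone methides from o-hydroxybenzhydrols with styrenes and enol ethers.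

Step 20
Reactants: 31 icosa-O-benzyl-epigallocatechin-(4β→8)-epigallocatechin 3-O-gallate-(4β→8)-epigallocatechin
Product: 32 (−)-epigallocatechin-(4β→8)-(−)-epigallocatechin 3-O-gallate-(4β→8)-(−)-epigallocatechin
Conditions: H2 (1 atm), Pd(OH)2/C, THF/MeOH/H2O, rt; filtration and lyophilisation under argon
Reagents that add atoms: none
Why: Hydrogenolysis of the twenty benzyl ethers under neutral conditions; the aryl ester and the interflavan C–C bonds are not cleaved, and no stereocentre is affected.

## Compound list

1 | (S)-4-benzyl-3-[(benzyloxy)acetyl]oxazolidin-2-one | O=C(COCc1ccccc1)N1[C@@H](Cc2ccccc2)COC1=O | starting material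
2 | 3,4,5-tris(benzyloxy)benzaldehyde | O=Cc1cc(OCc2ccccc2)c(OCc2ccccc2)c(OCc2ccccc2)c1 | starting material
3 | dibutylboron (Z)-enolate of 1 (not isolated) | CCCCB(CCCC)O/C(=C\OCc1ccccc1)N1[C@@H](Cc2ccccc2)COC1=O | intermediate
4 | (S)-4-benzyl-3-[(2S,3R)-2-(benzyloxy)-3-hydroxy-3-[3,4,5-tris(benzyloxy)phenyl]propanoyl]oxazolidin-2-one | O[C@H](c6cc(OCc5ccccc5)c(OCc5ccccc5)c(OCc5ccccc5)c6)[C@H](OCc5ccccc5)C(=O)N1[C@@H](Cc2ccccc2)COC1=O | intermediate
5 | (1R,2R)-2-(benzyloxy)-1-[3,4,5-tris(benzyloxy)phenyl]propane-1,3-diol | O[C@H](c6cc(OCc5ccccc5)c(OCc5ccccc5)c(OCc5ccccc5)c6)[C@H](OCc5ccccc5)CO | intermediate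
6 | (2R,3R)-2-(benzyloxy)-3-hydroxy-3-[3,4,5-tris(benzyloxy)phenyl]propyl 4-methylbenzenesulfonate | O[C@H](c6cc(OCc5ccccc5)c(OCc5ccccc5)c(OCc5ccccc5)c6)[C@H](OCc5ccccc5)COS(=O)(=O)c1ccc(C)cc1 | intermediate
7 | 3,5-bis(benzyloxy)phenol | Oc1cc(OCc2ccccc2)cc(OCc2ccccc2)c1 | starting material
8 | 3,5-bis(benzyloxy)-2-iodophenol | Oc1cc(OCc2ccccc2)cc(OCc2ccccc2)c1I | intermediate
9 | [3,5-bis(benzyloxy)-2-iodophenoxy]tri(propan-2-yl)silane | CC(C)[Si](C(C)C)(C(C)C)Oc1cc(OCc2ccccc2)cc(OCc2ccccc2)c1I | intermediate
10 | [2,4-bis(benzyloxy)-6-(triisopropylsilyloxy)phenyl]magnesium iodide (not isolated) | CC(C)[Si](C(C)C)(C(C)C)Oc1cc(OCc2ccccc2)cc(OCc2ccccc2)c1[Mg]I | intermediate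
11 | (1R,2R)-2-(benzyloxy)-3-[2,4-bis(benzyloxy)-6-(triisopropylsilyloxy)phenyl]-1-[3,4,5-tris(benzyloxy)phenyl]propan-1-ol (not isolated) | O[C@H](c6cc(OCc5ccccc5)c(OCc5ccccc5)c(OCc5ccccc5)c6)[C@H](OCc5ccccc5)Cc1c(OCc5ccccc5)cc(OCc5ccccc5)cc1O[Si](C(C)C)(C(C)C)C(C)C | intermediate
12 | (1R,2R)-2-(benzyloxy)-3-[2,4-bis(benzyloxy)-6-hydroxyphenyl]-1-[3,4,5-tris(benzyloxy)phenyl]propan-1-ol | O[C@H](c6cc(OCc5ccccc5)c(OCc5ccccc5)c(OCc5ccccc5)c6)[C@H](OCc5ccccc5)Cc1c(OCc5ccccc5)cc(OCc5ccccc5)cc1O | intermediate
13 | (1R,2R)-2-(benzyloxy)-3-[4,6-bis(benzyloxy)-2-hydroxy-3-iodophenyl]-1-[3,4,5-tris(benzyloxy)phenyl]propan-1-ol | O[C@H](c6cc(OCc5ccccc5)c(OCc5ccccc5)c(OCc5ccccc5)c6)[C@H](OCc5ccccc5)Cc1c(OCc5ccccc5)cc(OCc5ccccc5)c(I)c1O | intermediate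
14 | 3,5-bis(benzyloxy)-2-[(2R,3R)-2-(benzyloxy)-3-hydroxy-3-[3,4,5-tris(benzyloxy)phenyl]propyl]-6-iodophenyl 4-chlorobenzenesulfonate (aryne precursor) | O[C@H](c6cc(OCc5ccccc5)c(OCc5ccccc5)c(OCc5ccccc5)c6)[C@H](OCc5ccccc5)Cc1c(OCc5ccccc5)cc(OCc5ccccc5)c(I)c1OS(=O)(=O)c1ccc(Cl)cc1 | intermediate
15 | (−)-epigallocatechin | Oc1cc(O)c2c(c1)O[C@H](c1cc(O)c(O)c(O)c1)[C@H](O)C2 | starting material
16 | 5,7,3',4',5'-penta-O-benzyl-(−)-epigallocatechin | C1c2c(OCc5ccccc5)cc(OCc5ccccc5)cc2O[C@H](c6cc(OCc5ccccc5)c(OCc5ccccc5)c(OCc5ccccc5)c6)[C@@H]1O | intermediate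
17 | 3,5,7,3',4',5'-hexa-O-benzyl-(−)-epigallocatechin | C1c2c(OCc5ccccc5)cc(OCc5ccccc5)cc2O[C@H](c6cc(OCc5ccccc5)c(OCc5ccccc5)c(OCc5ccccc5)c6)[C@@H]1OCc5ccccc5 | intermediate
18 | 4β-(2-ethoxyethoxy)-3,5,7,3',4',5'-hexa-O-benzyl-(−)-epigallocatechin (3,4-trans) | CCOCCO[C@H]1c2c(OCc5ccccc5)cc(OCc5ccccc5)cc2O[C@H](c6cc(OCc5ccccc5)c(OCc5ccccc5)c(OCc5ccccc5)c6)[C@@H]1OCc5ccccc5 | intermediate
19 | 3,5-bis(benzyloxy)-2-[3,5,7,3',4',5'-hexa-O-benzyl-(−)-epigallocatechin-4β-yl]phenol | Oc1cc(OCc5ccccc5)cc(OCc5ccccc5)c1[C@H]3c4c(OCc5ccccc5)cc(OCc5ccccc5)cc4O[C@H](c6cc(OCc5ccccc5)c(OCc5ccccc5)c(OCc5ccccc5)c6)[C@@H]3OCc5ccccc5 | intermediate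
20 | 4,6-bis(benzyloxy)-2-hydroxy-3-[3,5,7,3',4',5'-hexa-O-benzyl-(−)-epigallocatechin-4β-yl]benzaldehyde | O=Cc2c(OCc5ccccc5)cc(OCc5ccccc5)c([C@H]3c4c(OCc5ccccc5)cc(OCc5ccccc5)cc4O[C@H](c6cc(OCc5ccccc5)c(OCc5ccccc5)c(OCc5ccccc5)c6)[C@@H]3OCc5ccccc5)c2O | intermediate
21 | 2-(allyloxy)-4,6-bis(benzyloxy)-3-[3,5,7,3',4',5'-hexa-O-benzyl-(−)-epigallocatechin-4β-yl]benzaldehyde | O=Cc2c(OCc5ccccc5)cc(OCc5ccccc5)c([C@H]3c4c(OCc5ccccc5)cc(OCc5ccccc5)cc4O[C@H](c6cc(OCc5ccccc5)c(OCc5ccccc5)c(OCc5ccccc5)c6)[C@@H]3OCc5ccccc5)c2OCC=C | intermediate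
22 | C8-chloromagnesio derivative of the chloromagnesium alkoxide of 14 (not isolated) | Cl[Mg]O[C@H](c6cc(OCc5ccccc5)c(OCc5ccccc5)c(OCc5ccccc5)c6)[C@H](OCc5ccccc5)Cc1c(OCc5ccccc5)cc(OCc5ccccc5)c([Mg]Cl)c1OS(=O)(=O)c1ccc(Cl)cc1 | intermediate
23 | C8–C8a aryne bearing the tethered chloromagnesium alkoxide (not isolated) | Cl[Mg]O[C@H](c6cc(OCc5ccccc5)c(OCc5ccccc5)c(OCc5ccccc5)c6)[C@H](OCc5ccccc5)CC1=C(OCc5ccccc5)C=C(OCc5ccccc5)C#C1 | intermediate
24 | [3,5,7,3',4',5'-hexa-O-benzyl-(−)-epigallocatechin-8-yl]magnesium chloride (not isolated) | Cl[Mg]c1c(OCc5ccccc5)cc(OCc5ccccc5)c2c1O[C@H](c6cc(OCc5ccccc5)c(OCc5ccccc5)c(OCc5ccccc5)c6)[C@H](OCc5ccccc5)C2 | intermediate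
25 | [2-(allyloxy)-4,6-bis(benzyloxy)-3-(hexa-O-benzyl-epigallocatechin-4β-yl)phenyl](hexa-O-benzyl-epigallocatechin-8-yl)methanol, both carbinol epimers | OC(c2c(OCc5ccccc5)cc(OCc5ccccc5)c3c2O[C@H](c6cc(OCc5ccccc5)c(OCc5ccccc5)c(OCc5ccccc5)c6)[C@H](OCc5ccccc5)C3)c2c(OCc5ccccc5)cc(OCc5ccccc5)c([C@H]3c4c(OCc5ccccc5)cc(OCc5ccccc5)cc4O[C@H](c6cc(OCc5ccccc5)c(OCc5ccccc5)c(OCc5ccccc5)c6)[C@@H]3OCc5ccccc5)c2OCC=C | intermediate
26 | 1,2,3-tris(benzyloxy)-5-ethynylbenzene | C#Cc1cc(OCc2ccccc2)c(OCc2ccccc2)c(OCc2ccccc2)c1 | intermediate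
27 | 3,4,5-tris(benzyloxy)benzoic acid | OC(=O)c1cc(OCc2ccccc2)c(OCc2ccccc2)c(OCc2ccccc2)c1 | starting material
28 | (Z)-2-[3,4,5-tris(benzyloxy)phenyl]ethenyl 3,4,5-tris(benzyloxy)benzoate | O=C(O/C=C\c1cc(OCc2ccccc2)c(OCc2ccccc2)c(OCc2ccccc2)c1)c1cc(OCc2ccccc2)c(OCc2ccccc2)c(OCc2ccccc2)c1 | intermediate
29 | [4,6-bis(benzyloxy)-2-hydroxy-3-(hexa-O-benzyl-epigallocatechin-4β-yl)phenyl](hexa-O-benzyl-epigallocatechin-8-yl)methanol, both carbinol epimers | OC(c2c(OCc5ccccc5)cc(OCc5ccccc5)c3c2O[C@H](c6cc(OCc5ccccc5)c(OCc5ccccc5)c(OCc5ccccc5)c6)[C@H](OCc5ccccc5)C3)c2c(OCc5ccccc5)cc(OCc5ccccc5)c([C@H]3c4c(OCc5ccccc5)cc(OCc5ccccc5)cc4O[C@H](c6cc(OCc5ccccc5)c(OCc5ccccc5)c(OCc5ccccc5)c6)[C@@H]3OCc5ccccc5)c2O | intermediate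
30 | o-quinone methide of the middle ring A with the bottom unit on the methide carbon and the top unit at C8 (not isolated) | O=C1C([C@H]3c4c(OCc5ccccc5)cc(OCc5ccccc5)cc4O[C@H](c6cc(OCc5ccccc5)c(OCc5ccccc5)c(OCc5ccccc5)c6)[C@@H]3OCc5ccccc5)=C(OCc5ccccc5)C=C(OCc5ccccc5)C1=Cc2c(OCc5ccccc5)cc(OCc5ccccc5)c3c2O[C@H](c6cc(OCc5ccccc5)c(OCc5ccccc5)c(OCc5ccccc5)c6)[C@H](OCc5ccccc5)C3 | intermediate
31 | icosa-O-benzyl-epigallocatechin-(4β→8)-epigallocatechin 3-O-gallate-(4β→8)-epigallocatechin | O=C(O[C@@H]1[C@@H](c2c(OCc5ccccc5)cc(OCc5ccccc5)c3c2O[C@H](c6cc(OCc5ccccc5)c(OCc5ccccc5)c(OCc5ccccc5)c6)[C@H](OCc5ccccc5)C3)c2c(OCc5ccccc5)cc(OCc5ccccc5)c([C@H]3c4c(OCc5ccccc5)cc(OCc5ccccc5)cc4O[C@H](c6cc(OCc5ccccc5)c(OCc5ccccc5)c(OCc5ccccc5)c6)[C@@H]3OCc5ccccc5)c2O[C@@H]1c6cc(OCc5ccccc5)c(OCc5ccccc5)c(OCc5ccccc5)c6)c7cc(OCc5ccccc5)c(OCc5ccccc5)c(OCc5ccccc5)c7 | intermediate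
32 | (−)-epigallocatechin-(4β→8)-(−)-epigallocatechin 3-O-gallate-(4β→8)-(−)-epigallocatechin (CNP0278699.1) | O=C(O[C@@H]1[C@@H](c2c(O)cc(O)c3c2O[C@H](c2cc(O)c(O)c(O)c2)[C@H](O)C3)c2c(O)cc(O)c([C@H]3c4c(O)cc(O)cc4O[C@H](c4cc(O)c(O)c(O)c4)[C@@H]3O)c2O[C@@H]1c1cc(O)c(O)c(O)c1)c1cc(O)c(O)c(O)c1 | target

## Step count and least certain steps

Total step count: 20. Longest linear sequence: 10 steps (steps 1, 2, 3, 6, 7, 8, 15, 18, 19, 20); the branch from 15 through steps 9 to 14 and on through steps 15, 18, 19 and 20 is equally long.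

Step 15 (key step, proposed new method). Three things are most likely to go wrong:
- The chloromagnesium alkoxide may be too weak a nucleophile, so the aryne is consumed by intermolecular paths: attack by residual Grignard reagent or chloride, or by another arylmagnesium.
- The alkoxide may be sulfonylated by the neighbouring sulfonate before the exchange.
- The arylmagnesium 24 may be protonated before it adds to the very hindered, electron-rich aldehyde, which would give 17 and not 25.

Fallback by known chemistry, with no aryne: set out from 17, which is the bottom unit with hydrogen at C8. Bromination with N-bromosuccinimide (CH2Cl2, −78 → 0 °C) should give 8-bromo-3,5,7,3',4',5'-hexa-O-benzyl-(−)-epigallocatechin F1, as halogenation of 5,7-dibenzyloxyflavans goes to C8. Bromine–lithium exchange with n-BuLi (THF, −78 °C) and addition of the aryllithium to aldehyde 21 comes back to the route at 25.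

Step 19 (proposed new method). Three things are most likely to go wrong:
- Stereochemical integrity may be lost through a stepwise cationic pathway: the intermediate benzylic cation can rotate, giving the 2,3-trans series, or close on either face.
- The C8 flavanyl group may override the catalyst, so the wrong diene face reacts.
- The strongly stabilised quinone methide may be too unreactive towards a weak dienophile, so Friedel–Crafts attack by the free C6 and C8 positions of other molecules competes.

The fallback changes the approach to known cationic interflavan coupling. Set out from 16 and 27: esterification (DCC, DMAP, CH2Cl2) gives 5,7,3',4',5'-penta-O-benzyl-(−)-epigallocatechin 3-O-(3,4,5-tri-O-benzylgallate) F2. Oxidation with DDQ and 2-ethoxyethanol gives its 4β-(2-ethoxyethoxy) derivative F3. TMSOTf-mediated coupling of F3 with an excess of 17 (CH2Cl2, −78 °C, attack at C8 of 17, anti to the 3-acyloxy group) gives the perbenzylated epigallocatechin 3-O-gallate-(4β→8)-epigallocatechin dimer F4. A second TMSOTf-mediated coupling, of electrophile 18 with F4 at C8 of its galloylated upper unit, comes back to the route at 31.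

Step 6. The substitution at the primary carbon, which is β-branched and β-oxygenated, by a di-ortho-substituted arylcopper species may be slow. Elimination to an enol ether, closure of the γ-alkoxide to an oxetane, or protonation of 10 could then take over. The fallback replaces substitution by carbonyl addition and ionic deoxygenation. Set out from 5: selective oxidation of the primary alcohol (TEMPO, PhI(OAc)2, CH2Cl2) gives (2S,3R)-2-(benzyloxy)-3-hydroxy-3-[3,4,5-tris(benzyloxy)phenyl]propanal F5. Addition of an excess of 10 gives 2-(benzyloxy)-1-[2,4-bis(benzyloxy)-6-(triisopropylsilyloxy)phenyl]-3-[3,4,5-tris(benzyloxy)phenyl]propane-1,3-diol F6 as a mixture at the new carbinol. Et3SiH with CF3CO2H (CH2Cl2, −78 °C) removes the hydroxyl on the carbon attached to the trioxygenated ring, which ionises far more easily than the other benzylic position. This comes back to the route at 11, which is desilylated with TBAF to 12 as in step 6.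

Step 12. Alkylation may occur at the carbon para to the hydroxyl or at two carbons of 7, and O-alkylation may persist, because the free cation discriminates only by sterics. The fallback replaces the free cation by delivery within a metal phenoxide. Set out from 7: EtMgBr gives bromomagnesium 3,5-bis(benzyloxy)phenoxide F7. In CH2Cl2/toluene F7 coordinates the leaving ether oxygen of 18 and should transfer the flavan-4-yl group to its own ortho carbon through a cyclic transition state. This comes back to the route at 19.

Step 7. Iodination may go para to the hydroxyl (between the two benzyloxy groups), or a second iodine may enter there. The fallback brings the iodine in before the side chain. Set out from 7: two equivalents of NIS should give 3,5-bis(benzyloxy)-2,6-diiodophenol F8, and TIPSOTf with 2,6-lutidine gives [3,5-bis(benzyloxy)-2,6-diiodophenoxy]tri(propan-2-yl)silane F9. Exchange of one iodine with iPrMgCl·LiCl and CuI-catalysed coupling with the chloromagnesium alkoxide of 6 gives (1R,2R)-2-(benzyloxy)-3-[4,6-bis(benzyloxy)-3-iodo-2-(triisopropylsilyloxy)phenyl]-1-[3,4,5-tris(benzyloxy)phenyl]propan-1-ol F10. TBAF comes back to the route at 13.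

## Further compounds

F1 | step 15 | 8-bromo-3,5,7,3',4',5'-hexa-O-benzyl-(−)-epigallocatechin | Brc1c(OCc5ccccc5)cc(OCc5ccccc5)c2c1O[C@H](c6cc(OCc5ccccc5)c(OCc5ccccc5)c(OCc5ccccc5)c6)[C@H](OCc5ccccc5)C2
F2 | step 19 | 5,7,3',4',5'-penta-O-benzyl-(−)-epigallocatechin 3-O-(3,4,5-tri-O-benzylgallate) | O=C(O[C@@H]1Cc2c(OCc5ccccc5)cc(OCc5ccccc5)cc2O[C@@H]1c6cc(OCc5ccccc5)c(OCc5ccccc5)c(OCc5ccccc5)c6)c7cc(OCc5ccccc5)c(OCc5ccccc5)c(OCc5ccccc5)c7
F3 | step 19 | 4β-(2-ethoxyethoxy)-5,7,3',4',5'-penta-O-benzyl-(−)-epigallocatechin 3-O-(3,4,5-tri-O-benzylgallate) | O=C(O[C@@H]1[C@@H](OCCOCC)c2c(OCc5ccccc5)cc(OCc5ccccc5)cc2O[C@@H]1c6cc(OCc5ccccc5)c(OCc5ccccc5)c(OCc5ccccc5)c6)c7cc(OCc5ccccc5)c(OCc5ccccc5)c(OCc5ccccc5)c7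
F4 | step 19 | perbenzylated epigallocatechin 3-O-gallate-(4β→8)-epigallocatechin dimer | O=C(O[C@@H]1[C@@H](c2c(OCc5ccccc5)cc(OCc5ccccc5)c3c2O[C@H](c6cc(OCc5ccccc5)c(OCc5ccccc5)c(OCc5ccccc5)c6)[C@H](OCc5ccccc5)C3)c2c(OCc5ccccc5)cc(OCc5ccccc5)cc2O[C@@H]1c6cc(OCc5ccccc5)c(OCc5ccccc5)c(OCc5ccccc5)c6)c7cc(OCc5ccccc5)c(OCc5ccccc5)c(OCc5ccccc5)c7
F5 | step 6 | (2S,3R)-2-(benzyloxy)-3-hydroxy-3-[3,4,5-tris(benzyloxy)phenyl]propanal | O[C@H](c6cc(OCc5ccccc5)c(OCc5ccccc5)c(OCc5ccccc5)c6)[C@H](OCc5ccccc5)C=O
F6 | step 6 | 2-(benzyloxy)-1-[2,4-bis(benzyloxy)-6-(triisopropylsilyloxy)phenyl]-3-[3,4,5-tris(benzyloxy)phenyl]propane-1,3-diol (2S,3R; epimers at C1) | O[C@H](c6cc(OCc5ccccc5)c(OCc5ccccc5)c(OCc5ccccc5)c6)[C@H](OCc5ccccc5)C(O)c1c(OCc5ccccc5)cc(OCc5ccccc5)cc1O[Si](C(C)C)(C(C)C)C(C)C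
F7 | step 12 | bromomagnesium 3,5-bis(benzyloxy)phenoxide | Br[Mg]Oc1cc(OCc2ccccc2)cc(OCc2ccccc2)c1
F8 | step 7 | 3,5-bis(benzyloxy)-2,6-diiodophenol | Oc1c(I)c(OCc2ccccc2)cc(OCc2ccccc2)c1I
F9 | step 7 | [3,5-bis(benzyloxy)-2,6-diiodophenoxy]tri(propan-2-yl)silane | CC(C)[Si](C(C)C)(C(C)C)Oc1c(I)c(OCc2ccccc2)cc(OCc2ccccc2)c1I
F10 | step 7 | (1R,2R)-2-(benzyloxy)-3-[4,6-bis(benzyloxy)-3-iodo-2-(triisopropylsilyloxy)phenyl]-1-[3,4,5-tris(benzyloxy)phenyl]propan-1-ol | O[C@H](c6cc(OCc5ccccc5)c(OCc5ccccc5)c(OCc5ccccc5)c6)[C@H](OCc5ccccc5)Cc1c(OCc5ccccc5)cc(OCc5ccccc5)c(I)c1O[Si](C(C)C)(C(C)C)C(C)C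
A1 | alternative 1 | benzannulation product: perbenzylated top–middle dimer gallate carrying on the middle C4 the new bottom ring A (free C8a hydroxyl, C7 triisopropylsilyl ether, C5 benzyl ether) with the open C2/C3 chain at C4a | O=C(O[C@@H]1[C@@H](c8c(O[Si](C(C)C)(C(C)C)C(C)C)cc(OCc5ccccc5)c(C[C@@H](OCc5ccccc5)[C@@H](O[Si](C)(C)C(C)(C)C)c6cc(OCc5ccccc5)c(OCc5ccccc5)c(OCc5ccccc5)c6)c8O)c2c(OCc5ccccc5)cc(OCc5ccccc5)c([C@H]3c4c(OCc5ccccc5)cc(OCc5ccccc5)cc4O[C@H](c6cc(OCc5ccccc5)c(OCc5ccccc5)c(OCc5ccccc5)c6)[C@@H]3OCc5ccccc5)c2O[C@@H]1c6cc(OCc5ccccc5)c(OCc5ccccc5)c(OCc5ccccc5)c6)c7cc(OCc5ccccc5)c(OCc5ccccc5)c(OCc5ccccc5)c7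
A2 | alternative 2 | perbenzylated middle–bottom dimer gallate carrying at the middle C8 a 5,7-bis(benzyloxy)chroman-2-ol joined through C4 (lactol anomers) | O=C(O[C@@H]1[C@@H](c2c(OCc5ccccc5)cc(OCc5ccccc5)c3c2O[C@H](c6cc(OCc5ccccc5)c(OCc5ccccc5)c(OCc5ccccc5)c6)[C@H](OCc5ccccc5)C3)c2c(OCc5ccccc5)cc(OCc5ccccc5)c([C@H]3c4c(OCc5ccccc5)cc(OCc5ccccc5)cc4OC(O)C3)c2O[C@@H]1c6cc(OCc5ccccc5)c(OCc5ccccc5)c(OCc5ccccc5)c6)c7cc(OCc5ccccc5)c(OCc5ccccc5)c(OCc5ccccc5)c7
A3 | alternative 3 | perbenzylated trimer gallate with free 3-hydroxyl and a C6 bromide on the bottom unit | O=C(O[C@@H]1[C@@H](c2c(OCc5ccccc5)c(Br)c(OCc5ccccc5)c3c2O[C@H](c6cc(OCc5ccccc5)c(OCc5ccccc5)c(OCc5ccccc5)c6)[C@H](O)C3)c2c(OCc5ccccc5)cc(OCc5ccccc5)c([C@H]3c4c(OCc5ccccc5)cc(OCc5ccccc5)cc4O[C@H](c6cc(OCc5ccccc5)c(OCc5ccccc5)c(OCc5ccccc5)c6)[C@@H]3OCc5ccccc5)c2O[C@@H]1c6cc(OCc5ccccc5)c(OCc5ccccc5)c(OCc5ccccc5)c6)c7cc(OCc5ccccc5)c(OCc5ccccc5)c(OCc5ccccc5)c7
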